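**Assumption:** the SMILES is read as 2Z, 6R, 7S (cis‑epoxide, C5 and C8 on the same side), 10E, 12R, with locants C1 (CH2OAc) to C16 along the chain; bought reagents that put no carbon into the target carry no number.

## Retrosynthetic overview

1. C12–C13 is made last: reagent‑controlled 2‑isopropylallylboration of epoxy‑enal 11 sets 12R.
2. The oxirane, the only ring, is formed in step 5 by Shi epoxidation of the 6Z olefin of trienal 10; the Z geometry becomes the cis‑(6R,7S) epoxide.
3. C10=C11 comes from an E‑selective Wittig reaction of aldehyde 8 with Ph3P=C(CH3)CHO.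
4. Key bond C7–C8: Negishi coupling of (Z)‑vinyl iodide 5 with a β‑zincio acetal, a propanal homoenolate (d3), which joins two acceptor carbons and fixes 6Z.
5. Iodide 5 comes from neryl acetate (2Z bought) by selective ozonolysis to the C1–C6 aldehyde 3 and Zhao iodo‑olefination.

## Route

Step 1
Reactants: 1 neryl acetate [(2Z)-3,7-dimethylocta-2,6-dien-1-yl acetate]
Product: 3 (2Z)-3-methyl-6-oxohex-2-en-1-yl acetate, via ozonide 2 (not isolated)
Conditions: O3 (1 equiv, Sudan Red 7B end point), CH2Cl2, −78 °C; then Me2S, −78 → 23 °C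
Reagents that add atoms: ozone, [O-][O+]=O
Why: Criegee ozonolysis cleaves the electron‑rich 6,7‑olefin well before the 2,3‑olefin, which is deactivated by the allylic acetate, so the bought 2Z geometry is untouched and Me2S reduces ozonide 2 to the aldehyde.

Step 2
Reactants: 3 (2Z)-3-methyl-6-oxohex-2-en-1-yl acetate; 4 ethyltriphenylphosphonium iodide
Product: 5 (2Z,6Z)-7-iodo-3-methylocta-2,6-dien-1-yl acetate
Conditions: 4, n-BuLi, THF, 0 → 23 °C; I2, −78 °C; NaN(SiMe3)2, −20 °C; then 3, −78 → −20 °C
Reagents that add atoms: iodine, [I][I]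
Why: Zhao's α‑iodo Wittig olefination runs under kinetic control through the cis‑oxaphosphetane and gives the (Z)-2-iodo-2-alkene with iodine cis to the chain (typically at least 10:1), while the ylide leaves the acetate alone at −78 °C.

Step 3
Reactants: 5 (2Z,6Z)-7-iodo-3-methylocta-2,6-dien-1-yl acetate; 6 3-bromo-1,1-dimethoxypropane
Product: 8 (2Z,6Z)-3,7-dimethyl-10-oxodeca-2,6-dien-1-yl acetate, via dimethyl acetal 7 (not isolated)
Conditions: 6, Zn dust, LiCl, THF, 50 °C; then 5, PdCl2(dppf) (5 mol %), THF, 23 °C; then 1 M aq. HCl, 0 → 23 °C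
Reagents that add atoms: water, O
Why: Negishi sp2–sp3 cross‑coupling in which the β‑zincio acetal serves as a propanal homoenolate (d3 reagent), so that C7 (electrophilic vinyl iodide carbon) is joined to C8 (the β‑carbon of an aldehyde, normally itself an acceptor), a pairing the vinyl‑metal/acrolein alternative cannot deliver because 5 cannot be metalated beside its acetate; zerovalent palladium inserts into C–I far faster than it ionises the trisubstituted allylic acetate, the coupling retains olefin geometry (6Z), and the acidic work‑up cleaves the acetal.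

Step 4
Reactants: 8 (2Z,6Z)-3,7-dimethyl-10-oxodeca-2,6-dien-1-yl acetate; 9 2-(triphenylphosphoranylidene)propanal
Product: 10 (2Z,6Z,10E)-3,7,11-trimethyl-12-oxododeca-2,6,10-trien-1-yl acetate
Conditions: 9 (1.3 equiv), toluene, 90 °C
Reagents that add atoms: none
Why: Wittig olefination with a stabilised formyl ylide is aldehyde‑selective and E‑selective (above 95:5), placing C9 trans to the formyl group as 10E requires.

Step 5
Reactants: 10 (2Z,6Z,10E)-3,7,11-trimethyl-12-oxododeca-2,6,10-trien-1-yl acetate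
Product: 11 (2Z)-3-methyl-5-[(2R,3S)-3-methyl-3-[(3E)-4-methyl-5-oxopent-3-en-1-yl]oxiran-2-yl]pent-2-en-1-yl acetate
Conditions: Shi D‑fructose‑derived ketone (0.3 equiv), Oxone (2KHSO5·KHSO4·K2SO4), K2CO3, Bu4NHSO4, MeCN–CH2(OMe)2–aq. Na2B4O7 buffer (pH 10.5), −10 → 0 °C
Reagents that add atoms: potassium peroxymonosulfate, [K+].[O-]S(=O)(=O)OO
Why: Shi asymmetric epoxidation (chiral dioxirane, spiro transition state) attacks only the electron‑rich 6,7‑olefin, since the 2,3‑ and 10,11‑olefins are deactivated by the acetate and the formyl group, and the D‑fructose ketone delivers oxygen to the face that gives R at the CH carbon (as in its R,R epoxides of trans and trisubstituted olefins), which on the 6Z olefin is the cis‑epoxide 6R,7S.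

Step 6
Reactants: 11 (2Z)-3-methyl-5-[(2R,3S)-3-methyl-3-[(3E)-4-methyl-5-oxopent-3-en-1-yl]oxiran-2-yl]pent-2-en-1-yl acetate; 12 2,3-dimethylbut-1-ene
Product: 14 (2Z)-5-[(2R,3S)-3-[(3E,5R)-5-hydroxy-4,8-dimethyl-7-methylidenenon-3-en-1-yl]-3-methyloxiran-2-yl]-3-methylpent-2-en-1-yl acetate, via borinate 13 (not isolated)
Conditions: 12, n-BuLi, KOtBu, THF, −78 → −50 °C; (+)-Ipc2BOMe [from (−)-α-pinene], −78 °C; BF3·OEt2 (1.2 equiv), −78 °C; then 11, THF–Et2O, −78 °C; then HOCH2CH2NH2, 23 °C
Reagents that add atoms: none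
Why: Brown asymmetric allylboration (chair Zimmerman–Traxler transition state, reagent control) with the (−)-α-pinene‑derived borane adds the symmetrical 2‑isopropylallyl group to the Re face of the enal to set 12R (the antipodal borane gives the S alcohol from α‑methyl enals), the alkoxides present bind all BF3 so the epoxide and acetate survive at −78 °C, and ethanolamine frees the alcohol from borinate 13 without base or peroxide.

## Compound list

1 | neryl acetate, (2Z)-3,7-dimethylocta-2,6-dien-1-yl acetate | CC(=O)OC/C=C(C)\CCC=C(C)C | starting material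
2 | (2Z)-5-(5,5-dimethyl-1,2,4-trioxolan-3-yl)-3-methylpent-2-en-1-yl acetate (ozonide, ring CH unassigned) | CC(=O)OC/C=C(C)\CCC1OOC(C)(C)O1 | intermediate
3 | (2Z)-3-methyl-6-oxohex-2-en-1-yl acetate | CC(=O)OC/C=C(C)\CCC=O | intermediate
4 | ethyltriphenylphosphonium iodide | CC[P+](c1ccccc1)(c1ccccc1)c1ccccc1.[I-] | starting material
5 | (2Z,6Z)-7-iodo-3-methylocta-2,6-dien-1-yl acetate | CC(=O)OC/C=C(C)\CC/C=C(\I)C | intermediate
6 | 3-bromo-1,1-dimethoxypropane | COC(CCBr)OC | starting material
7 | (2Z,6Z)-10,10-dimethoxy-3,7-dimethyldeca-2,6-dien-1-yl acetate | CC(=O)OC/C=C(C)\CC/C=C(C)\CCC(OC)OC | intermediate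
8 | (2Z,6Z)-3,7-dimethyl-10-oxodeca-2,6-dien-1-yl acetate | CC(=O)OC/C=C(C)\CC/C=C(C)\CCC=O | intermediate
9 | 2-(triphenylphosphoranylidene)propanal | CC(C=O)=P(c1ccccc1)(c1ccccc1)c1ccccc1 | starting material
10 | (2Z,6Z,10E)-3,7,11-trimethyl-12-oxododeca-2,6,10-trien-1-yl acetate | CC(=O)OC/C=C(C)\CC/C=C(C)\CC/C=C(\C)C=O | intermediate
11 | (2Z)-3-methyl-5-[(2R,3S)-3-methyl-3-[(3E)-4-methyl-5-oxopent-3-en-1-yl]oxiran-2-yl]pent-2-en-1-yl acetate | O=C/C(C)=C/CC[C@]1(C)O[C@@H]1CC/C(C)=C\COC(C)=O | intermediate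
12 | 2,3-dimethylbut-1-ene | C=C(C)C(C)C | starting material
13 | bis[(1S,2R,3S,5S)-2,6,6-trimethylbicyclo[3.1.1]heptan-3-yl]borinate of 14 (boron on the C12 oxygen) | C=C(C[C@@H](OB([C@H]1C[C@H]2C[C@@H]([C@@H]1C)C2(C)C)[C@H]1C[C@H]2C[C@@H]([C@@H]1C)C2(C)C)/C(C)=C/CC[C@]1(C)O[C@@H]1CC/C(C)=C\COC(C)=O)C(C)C | intermediate
14 | (2Z)-5-[(2R,3S)-3-[(3E,5R)-5-hydroxy-4,8-dimethyl-7-methylidenenon-3-en-1-yl]-3-methyloxiran-2-yl]-3-methylpent-2-en-1-yl acetate (CNP0299597.1) | C=C(C[C@@H](O)/C(C)=C/CC[C@]1(C)O[C@@H]1CC/C(C)=C\COC(C)=O)C(C)C | target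

## Step count and risks

Total steps: 6. Longest linear sequence: 6 (from neryl acetate 1).

**Step 5 (most likely to fail).** Oxone may over‑oxidise the free enal, and the ee of the Shi reaction on a Z‑trisubstituted dialkyl olefin is less well documented than for E olefins. Because C6/C7 and C12 are remote, a minor epoxide enantiomer would end up as a hard‑to‑separate diastereomer of 14. The fallback sets out from 8 and comes back at 11, placing the epoxidation before any enal exists. Aldehyde 8 is methylenated (Ph3PCH3Br, KN(SiMe3)2, THF, −78 → 0 °C) to (2Z,6Z)-3,7-dimethylundeca-2,6,10-trien-1-yl acetate F2. Its only electron‑rich trisubstituted olefin is epoxidised under the same Shi conditions to (2Z)-5-[(2R,3S)-3-(but-3-en-1-yl)-3-methyloxiran-2-yl]-3-methylpent-2-en-1-yl acetate F3. Cross‑metathesis of the terminal vinyl group with methacrolein (second‑generation Hoveyda–Grubbs catalyst, RuCl2(H2IMes)(=CH-C6H4-2-OiPr), CH2Cl2, 40 °C) then builds the E‑enal and returns to 11.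

**Step 3.** The zinc homoenolate may form sluggishly, or zerovalent palladium may ionise the allylic acetate in competition with the coupling. The fallback sets out from 5 and comes back at 7, replacing the organozinc by an organoborane. Acrolein dimethyl acetal is hydroborated with 9-BBN-H (THF, 23 °C) to 9-(3,3-dimethoxypropyl)-9-borabicyclo[3.3.1]nonane F1. This is coupled with 5 under B‑alkyl Suzuki–Miyaura conditions (PdCl2(dppf), Ph3As, Cs2CO3, DMF–THF–H2O, 23 °C) to give 7, which the same acidic work‑up takes on to 8.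

**Step 6.** The 2‑isopropylallyl borane is new in this form, so metalation efficiency, ee and epoxide tolerance are untested. The fallback sets out from 12 and 11 and comes back at 14, moving from a stoichiometric chiral borane to a chiral Lewis‑acid catalyst. Alkene 12 is metalated as before and quenched with Bu3SnCl to give tributyl(3-methyl-2-methylidenebutyl)stannane F4. Keck allylation of 11 with F4 ((R)-BINOL, Ti(OiPr)4, 4 Å sieves, CH2Cl2, −20 °C; Re‑face addition) gives the O-tributylstannyl ether of 14 F5, and KF work‑up releases 14.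

## Further compounds

F1 | step 3 | 9-(3,3-dimethoxypropyl)-9-borabicyclo[3.3.1]nonane | COC(CCB1C2CCCC1CCC2)OC
F2 | step 5 | (2Z,6Z)-3,7-dimethylundeca-2,6,10-trien-1-yl acetate | CC(=O)OC/C=C(C)\CC/C=C(C)\CCC=C
F3 | step 5 | (2Z)-5-[(2R,3S)-3-(but-3-en-1-yl)-3-methyloxiran-2-yl]-3-methylpent-2-en-1-yl acetate | C=CCC[C@]1(C)O[C@@H]1CC/C(C)=C\COC(C)=O
F4 | step 6 | tributyl(3-methyl-2-methylidenebutyl)stannane | C=C(C[Sn](CCCC)(CCCC)CCCC)C(C)C
F5 | step 6 | O-tributylstannyl ether of 14 | C=C(C[C@@H](O[Sn](CCCC)(CCCC)CCCC)/C(C)=C/CC[C@]1(C)O[C@@H]1CC/C(C)=C\COC(C)=O)C(C)C
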